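Ring A of the flavone is disconnected at C5–C6, C7–C8 and C8–C8a. A Dötz benzannulation of a 4-pyranon-3-yl (benzyloxy)carbene chromium complex with methoxyacetylene and one CO ligand builds that ring onto the finished rings B and C in one operation. It exploits the para C5–O/C8–O pair with C7–OMe beside C8–O: the carbene carbon becomes C5, the alkyne CH becomes C6, the alkyne C–OMe becomes C7 and CO becomes the only free phenol, C8–OH, where the acetate belongs. The precursor is a 2-H pyranone carrying the carbene at C3, benzyloxy at C5 and the dibenzyloxyphenyl group at C6. Acetylation and one hydrogenolysis finish the synthesis.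

Key step: step 8

Remarks on the chemistry (assumptions and design choices):
- The target has no stereocentre. The double-bond geometry of enaminone 6 and the transient stereocentre of 9 are of no consequence.
- The carbene oxygen carries benzyl, not methyl. C5–OBn then falls together with the three other benzyl ethers under neutral hydrogenolysis, which cannot touch C7–OMe or the C8 acetate.
- The acylchromate is made from the pyranone acid chloride and Na2Cr(CO)5, not from a C3-metallated pyranone. In such a species the C–metal bond lies anti to the ring C2–O bond (ring opening) and sits next to a free carbonyl.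
- Locants: in complex 18 the ring closes onto pyranone C2–H; C6 carries the aryl group. In the SMILES, Cr–CO bonds are written as cumulated double bonds and the η6 complex 22 as its two bonded fragments.

Step 1
Reactants: 1 tert-butyl acetate; 2 (benzyloxy)acetyl chloride
Product: 4 tert-butyl 4-(benzyloxy)-3-oxobutanoate, via lithium enolate of tert-butyl acetate 3 (not isolated)
Conditions: 1 (2.1 equiv), LiN(iPr)2 (2.1 equiv), THF, −78 °C; then 2, −78 °C; aq. NH4Cl
Reagents that add atoms: none
Why: Crossed Claisen condensation in which the preformed ester enolate is C-acylated by the acid chloride at low temperature, the second equivalent of enolate holding the product as its enolate so that it is not acylated again.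

Step 2
Reactants: 4 tert-butyl 4-(benzyloxy)-3-oxobutanoate; 5 N,N-dimethylformamide dimethyl acetal
Product: 6 tert-butyl 4-(benzyloxy)-2-[(dimethylamino)methylidene]-3-oxobutanoate
Conditions: 5 (1.2 equiv), toluene, rt
Reagents that add atoms: none
Why: Enaminone formation by condensation of the amide acetal with the active methylene between the two carbonyl groups, which is far more acidic than the CH2OBn position.

Step 3
Reactants: 6 tert-butyl 4-(benzyloxy)-2-[(dimethylamino)methylidene]-3-oxobutanoate; 7 3,4-bis(benzyloxy)benzoic acid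
Product: 10 tert-butyl 5-(benzyloxy)-6-[3,4-bis(benzyloxy)phenyl]-4-oxo-4H-pyran-3-carboxylate, via 3,4-bis(benzyloxy)benzoyl chloride 8 (not isolated), via C-aroylated enaminone 9 (not isolated)
Conditions: 7, (COCl)2, cat. DMF, CH2Cl2, 0 °C → rt, evaporate; 6, LiN(SiMe3)2 (2.5 equiv), THF, −78 °C; then 2 M aq. HCl, THF, rt
Reagents that add atoms: none
Why: In situ C-acylation of the γ-enolate of the enaminone gives a 1,3-diketone whose enol oxygen, on acidification, adds to the enamine carbon and expels dimethylamine (addition–elimination), closing the 4-pyranone with ester, benzyloxy and aryl groups already at C3, C5 and C6.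

Step 4
Reactants: 10 tert-butyl 5-(benzyloxy)-6-[3,4-bis(benzyloxy)phenyl]-4-oxo-4H-pyran-3-carboxylate
Product: 11 5-(benzyloxy)-6-[3,4-bis(benzyloxy)phenyl]-4-oxo-4H-pyran-3-carboxylic acid
Conditions: TFA/CH2Cl2 (1:4), 0 °C → rt
Reagents that add atoms: none
Why: Acidolysis of the tert-butyl ester with loss of isobutene frees the acid without hydroxide, which would open the pyranone at the doubly activated C2, while aryl and enol benzyl ethers tolerate TFA at room temperature.

Step 5
Reactants: 11 5-(benzyloxy)-6-[3,4-bis(benzyloxy)phenyl]-4-oxo-4H-pyran-3-carboxylic acid; 12 chromium hexacarbonyl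
Product: 16 tetramethylammonium pentacarbonyl{[5-(benzyloxy)-6-[3,4-bis(benzyloxy)phenyl]-4-oxo-4H-pyran-3-yl]carbonyl}chromate, via pyranone-3-carbonyl chloride 13 (not isolated), via disodium pentacarbonylchromate 14 (not isolated), via sodium acylchromate 15 (not isolated)
Conditions: 11, (COCl)2, cat. DMF, CH2Cl2, 0 °C → rt, evaporate; 12, NaC10H8 (2.0 equiv), THF, −78 °C; add 13 in THF, −78 → 0 °C; then Me4NBr, degassed H2O, 0 °C
Reagents that add atoms: tetramethylammonium bromide, C[N+](C)(C)C.[Br-]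
Why: Semmelhack–Hegedus acylmetalate synthesis, in which the dianion Na2Cr(CO)5 is acylated at chromium by the acid chloride and the acylchromate is secured as its tetramethylammonium salt, so that no carbanion is ever generated on the pyranone.

Step 6
Reactants: 16 tetramethylammonium pentacarbonyl{[5-(benzyloxy)-6-[3,4-bis(benzyloxy)phenyl]-4-oxo-4H-pyran-3-yl]carbonyl}chromate
Product: 18 pentacarbonyl{(benzyloxy)[5-(benzyloxy)-6-[3,4-bis(benzyloxy)phenyl]-4-oxo-4H-pyran-3-yl]methylidene}chromium, via acetoxycarbene complex 17 (not isolated)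
Conditions: AcBr (1.05 equiv), CH2Cl2, −40 °C; then BnOH (1.5 equiv), −40 °C → rt, Ar
Reagents that add atoms: benzyl alcohol, OCc1ccccc1
Why: Fischer carbene synthesis by the acyloxycarbene route, in which O-acetylation of the acylate gives a highly electrophilic acetoxycarbene and benzyl alcohol displaces acetate at the carbene carbon by addition–elimination.

Step 7
Reactants: 19 chloroacetaldehyde dimethyl acetal
Product: 21 methoxyacetylene, via sodium methoxyacetylide 20 (not isolated)
Conditions: NaNH2 (3.1 equiv), liq. NH3, −33 °C; then sat. aq. NH4Cl, −70 °C; distil into THF at −78 °C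
Reagents that add atoms: none
Why: Two successive base-induced β-eliminations (methanol, then HCl) give the ynol ether, which the third equivalent of amide holds as its sodium acetylide until the cold proton quench.

Step 8
Reactants: 18 pentacarbonyl{(benzyloxy)[5-(benzyloxy)-6-[3,4-bis(benzyloxy)phenyl]-4-oxo-4H-pyran-3-yl]methylidene}chromium; 21 methoxyacetylene
Product: 23 3,5-bis(benzyloxy)-2-[3,4-bis(benzyloxy)phenyl]-8-hydroxy-7-methoxy-4H-chromen-4-one, via ring A tricarbonylchromium complex 22 (not isolated)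
Conditions: 21 (4 equiv), degassed THF (0.05 M), 50 °C, sealed tube, Ar; then air, Et2O, rt
Reagents that add atoms: none
Why: Proposed new method: loss of one cis CO from 18 lets the ynol ether bind and insert into the Cr=C bond with its unsubstituted, nucleophilic carbon attacking the electrophilic carbene carbon, so that the new vinylcarbene carries OMe on the carbon next to chromium, and CO insertion then gives a dienylketene whose termini are the ketene carbon and pyranone C2–H. The closest known reaction type is the Dötz benzannulation of alkenyl(alkoxy)carbene chromium complexes with terminal alkynes, from which this case differs in the ynol ether partner and in the 4-pyranon-3-yl group on the carbene. Ring A closes by a thermal disrotatory 6π electrocyclisation of the dienylketene (bond C8–C8a), and tautomerisation of the cyclohexadienone gives the chromium-bound phenol 22, which air sets free. No stereocentre is formed. The step needs regioselective insertion (C–OMe beside the CO-derived carbon) and phenol formation in preference to five-membered ring closure; the first is secured because the steric rule for terminal alkynes and the polarisation of the ynol ether point the same way, the second by the alkenyl nature of the carbene, the unsubstituted C2–H terminus and THF as solvent.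

Step 9
Reactants: 23 3,5-bis(benzyloxy)-2-[3,4-bis(benzyloxy)phenyl]-8-hydroxy-7-methoxy-4H-chromen-4-one
Product: 24 3,5-bis(benzyloxy)-2-[3,4-bis(benzyloxy)phenyl]-7-methoxy-4-oxo-4H-chromen-8-yl acetate
Conditions: Ac2O, pyridine, cat. DMAP, CH2Cl2, 0 °C → rt
Reagents that add atoms: acetic anhydride, CC(=O)OC(C)=O
Why: DMAP-catalysed O-acetylation (nucleophilic acyl substitution) at the only free hydroxyl group, the C8 phenol created by the benzannulation.

Step 10
Reactants: 24 3,5-bis(benzyloxy)-2-[3,4-bis(benzyloxy)phenyl]-7-methoxy-4-oxo-4H-chromen-8-yl acetate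
Product: 25 gossypetin 7-methyl ether 8-acetate, 2-(3,4-dihydroxyphenyl)-3,5-dihydroxy-7-methoxy-4-oxo-4H-chromen-8-yl acetate
Conditions: H2 (1 atm), 10% Pd/C, EtOAc/THF, rt
Reagents that add atoms: none
Why: Heterogeneous hydrogenolysis of the four benzyl ethers under neutral conditions leaves the aryl acetate, the 7-methyl ether and the C2=C3 bond of the aromatic pyranone intact.

Compound list
1 | tert-butyl acetate | CC(=O)OC(C)(C)C | starting material
2 | (benzyloxy)acetyl chloride | O=C(Cl)COCc1ccccc1 | starting material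
3 | lithium enolate of tert-butyl acetate (lithium 1-tert-butoxyethen-1-olate) | [Li+].[O-]C(=C)OC(C)(C)C | intermediate (not isolated)
4 | tert-butyl 4-(benzyloxy)-3-oxobutanoate | CC(C)(C)OC(=O)CC(=O)COCc1ccccc1 | intermediate
5 | N,N-dimethylformamide dimethyl acetal | COC(OC)N(C)C | starting material
6 | tert-butyl 4-(benzyloxy)-2-[(dimethylamino)methylidene]-3-oxobutanoate (double-bond geometry not defined) | CC(C)(C)OC(=O)C(=CN(C)C)C(=O)COCc1ccccc1 | intermediate
7 | 3,4-bis(benzyloxy)benzoic acid | O=C(O)c1ccc(OCc2ccccc2)c(OCc2ccccc2)c1 | starting material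
8 | 3,4-bis(benzyloxy)benzoyl chloride | O=C(Cl)c1ccc(OCc2ccccc2)c(OCc2ccccc2)c1 | intermediate (not isolated)
9 | C-aroylated enaminone, tert-butyl 4-(benzyloxy)-5-[3,4-bis(benzyloxy)phenyl]-2-[(dimethylamino)methylidene]-3,5-dioxopentanoate (racemic at C4, enolisable) | CC(C)(C)OC(=O)C(=CN(C)C)C(=O)C(OCc1ccccc1)C(=O)c1ccc(OCc2ccccc2)c(OCc2ccccc2)c1 | intermediate (not isolated)
10 | tert-butyl 5-(benzyloxy)-6-[3,4-bis(benzyloxy)phenyl]-4-oxo-4H-pyran-3-carboxylate | CC(C)(C)OC(=O)c1coc(-c2ccc(OCc3ccccc3)c(OCc3ccccc3)c2)c(OCc2ccccc2)c1=O | intermediate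
11 | 5-(benzyloxy)-6-[3,4-bis(benzyloxy)phenyl]-4-oxo-4H-pyran-3-carboxylic acid | O=C(O)c1coc(-c2ccc(OCc3ccccc3)c(OCc3ccccc3)c2)c(OCc2ccccc2)c1=O | intermediate
12 | chromium hexacarbonyl | O=C=[Cr](=C=O)(=C=O)(=C=O)(=C=O)=C=O | starting material
13 | 5-(benzyloxy)-6-[3,4-bis(benzyloxy)phenyl]-4-oxo-4H-pyran-3-carbonyl chloride | O=C(Cl)c1coc(-c2ccc(OCc3ccccc3)c(OCc3ccccc3)c2)c(OCc2ccccc2)c1=O | intermediate (not isolated)
14 | disodium pentacarbonylchromate, Na2Cr(CO)5 | [Na+].[Na+].O=C=[Cr-2](=C=O)(=C=O)(=C=O)=C=O | intermediate (not isolated)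
15 | sodium pentacarbonyl{[5-(benzyloxy)-6-[3,4-bis(benzyloxy)phenyl]-4-oxo-4H-pyran-3-yl]carbonyl}chromate | [Na+].[O-]C(c1coc(-c2ccc(OCc3ccccc3)c(OCc3ccccc3)c2)c(OCc2ccccc2)c1=O)=[Cr](=C=O)(=C=O)(=C=O)(=C=O)=C=O | intermediate (not isolated)
16 | tetramethylammonium pentacarbonyl{[5-(benzyloxy)-6-[3,4-bis(benzyloxy)phenyl]-4-oxo-4H-pyran-3-yl]carbonyl}chromate | C[N+](C)(C)C.[O-]C(c1coc(-c2ccc(OCc3ccccc3)c(OCc3ccccc3)c2)c(OCc2ccccc2)c1=O)=[Cr](=C=O)(=C=O)(=C=O)(=C=O)=C=O | intermediate
17 | pentacarbonyl{(acetyloxy)[5-(benzyloxy)-6-[3,4-bis(benzyloxy)phenyl]-4-oxo-4H-pyran-3-yl]methylidene}chromium | CC(=O)OC(c1coc(-c2ccc(OCc3ccccc3)c(OCc3ccccc3)c2)c(OCc2ccccc2)c1=O)=[Cr](=C=O)(=C=O)(=C=O)(=C=O)=C=O | intermediate (not isolated)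
18 | pentacarbonyl{(benzyloxy)[5-(benzyloxy)-6-[3,4-bis(benzyloxy)phenyl]-4-oxo-4H-pyran-3-yl]methylidene}chromium | O=C=[Cr](=C=O)(=C=O)(=C=O)(=C=O)=C(OCc1ccccc1)c1coc(-c2ccc(OCc3ccccc3)c(OCc3ccccc3)c2)c(OCc2ccccc2)c1=O | intermediate (key-step precursor)
19 | chloroacetaldehyde dimethyl acetal | COC(CCl)OC | starting material
20 | sodium methoxyacetylide | [Na+].[C-]#COC | intermediate (not isolated)
21 | methoxyacetylene | COC#C | intermediate
22 | tricarbonyl{η6-3,5-bis(benzyloxy)-2-[3,4-bis(benzyloxy)phenyl]-8-hydroxy-7-methoxy-4H-chromen-4-one}chromium, chromium bound to ring A | COc1cc(OCc2ccccc2)c2c(=O)c(OCc3ccccc3)c(-c3ccc(OCc4ccccc4)c(OCc4ccccc4)c3)oc2c1O.O=C=[Cr](=C=O)=C=O | intermediate (not isolated)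
23 | 3,5-bis(benzyloxy)-2-[3,4-bis(benzyloxy)phenyl]-8-hydroxy-7-methoxy-4H-chromen-4-one | COc1cc(OCc2ccccc2)c2c(=O)c(OCc3ccccc3)c(-c3ccc(OCc4ccccc4)c(OCc4ccccc4)c3)oc2c1O | intermediate (key-step product)
24 | 3,5-bis(benzyloxy)-2-[3,4-bis(benzyloxy)phenyl]-7-methoxy-4-oxo-4H-chromen-8-yl acetate | COc1cc(OCc2ccccc2)c2c(=O)c(OCc3ccccc3)c(-c3ccc(OCc4ccccc4)c(OCc4ccccc4)c3)oc2c1OC(C)=O | intermediate
25 | gossypetin 7-methyl ether 8-acetate | COc1cc(O)c2c(=O)c(O)c(-c3ccc(O)c(O)c3)oc2c1OC(C)=O | target

Total step count: 10. Longest linear sequence: 9 steps (steps 1 to 6, then 8, 9 and 10); step 7 is a one-step side branch.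

Steps most likely to fail

1. Step 8 (carries the label). After insertion of the ynol ether, the doubly oxygen-stabilised vinylcarbene may fail to take up CO and close a five-membered ring onto C2 instead. The alkyne may also insert twice or oligomerise, and displacement of a CO ligand by the pyranone carbonyl may stall the sequence. The fallback uses known chemistry only, sets out from acid 7 and returns to the route at target 25. Hoesch acylation of phloroglucinol with (benzyloxy)acetonitrile (ZnCl2, HCl, Et2O; then hot water) would give 2-(benzyloxy)-1-(2,4,6-trihydroxyphenyl)ethanone F1. Acid 7 would be converted through chloride 8 and its own sodium salt into 3,4-bis(benzyloxy)benzoic anhydride F2. Allan–Robinson condensation of the ketone with this anhydride and the potassium salt of 7 (170–180 °C, then aqueous-ethanolic KOH to strip O-aroyl groups) should give 3-(benzyloxy)-2-[3,4-bis(benzyloxy)phenyl]-5,7-dihydroxy-4H-chromen-4-one F3. Methylation of the unchelated 7-OH (Me2SO4, 1 equiv, K2CO3, acetone) should give 3-(benzyloxy)-2-[3,4-bis(benzyloxy)phenyl]-5-hydroxy-7-methoxy-4H-chromen-4-one F4. Elbs persulfate oxidation (K2S2O8, aq. KOH/pyridine) attacks para to the 5-phenoxide, at C8, and should give the potassium 8-sulfate F5, which is hydrolysed (aq. HCl, Na2SO3, 80 °C) to 3-(benzyloxy)-2-[3,4-bis(benzyloxy)phenyl]-5,8-dihydroxy-7-methoxy-4H-chromen-4-one F6. Acetylation of the unchelated 8-OH (Ac2O, 1 equiv, pyridine, 0 °C) should leave the hydrogen-bonded 5-OH free and give 3-(benzyloxy)-2-[3,4-bis(benzyloxy)phenyl]-5-hydroxy-7-methoxy-4-oxo-4H-chromen-8-yl acetate F7. Hydrogenolysis as in step 10 then gives 25.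

2. Step 5. The chromate dianion may transfer an electron to the pyranone or add to its doubly activated C2 instead of being acylated at chromium. The fallback sets out from acid 11 and returns at salt 16. Protodecarboxylation of 11 (cat. Cu2O, 1,10-phenanthroline, NMP/quinoline, 160 °C) should give 3-(benzyloxy)-2-[3,4-bis(benzyloxy)phenyl]-4H-pyran-4-one F8. Iodination of the enone α-carbon C5 (I2, pyridine, CH2Cl2, rt) should give 3-(benzyloxy)-2-[3,4-bis(benzyloxy)phenyl]-5-iodo-4H-pyran-4-one F9. Iodine–magnesium exchange (iPrMgCl·LiCl, THF, −40 °C), chosen because a C–Mg bond is far less prone than a C–Li bond to β-elimination of the ring oxygen, should give the pyranonylmagnesium chloride F10. Its addition to chromium hexacarbonyl 12 (THF, −40 °C → rt) should give the chloromagnesium acylchromate F11, and cation exchange with Me4NBr in water returns 16.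

3. Step 6. The acetoxycarbene may decompose thermally before alcoholysis, or benzyl alcohol may add in conjugate fashion to C2 of the strongly electrophilic pyranonyl carbene. The fallback sets out from 16 and returns at target 25. O-Methylation with Me3OBF4 (CH2Cl2, 0 °C) should give the more robust methoxycarbene complex F12. Benzannulation with 21 under the conditions of step 8 should give, through the ring A tricarbonylchromium complex F13 and air, 3-(benzyloxy)-2-[3,4-bis(benzyloxy)phenyl]-8-hydroxy-5,7-dimethoxy-4H-chromen-4-one F14. Acetylation as in step 9 gives 3-(benzyloxy)-2-[3,4-bis(benzyloxy)phenyl]-5,7-dimethoxy-4-oxo-4H-chromen-8-yl acetate F15. BCl3 with pentamethylbenzene (CH2Cl2, −78 → 0 °C) then cleaves the three benzyl ethers and, through the boron chelate with C4=O, the 5-methyl ether, to give 25.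

Further compounds
F1 | step 8 | 2-(benzyloxy)-1-(2,4,6-trihydroxyphenyl)ethanone | O=C(COCc1ccccc1)c1c(O)cc(O)cc1O
F2 | step 8 | 3,4-bis(benzyloxy)benzoic anhydride | O=C(OC(=O)c1ccc(OCc2ccccc2)c(OCc2ccccc2)c1)c1ccc(OCc2ccccc2)c(OCc2ccccc2)c1
F3 | step 8 | 3-(benzyloxy)-2-[3,4-bis(benzyloxy)phenyl]-5,7-dihydroxy-4H-chromen-4-one | O=c1c(OCc2ccccc2)c(-c2ccc(OCc3ccccc3)c(OCc3ccccc3)c2)oc2cc(O)cc(O)c12
F4 | step 8 | 3-(benzyloxy)-2-[3,4-bis(benzyloxy)phenyl]-5-hydroxy-7-methoxy-4H-chromen-4-one | COc1cc(O)c2c(=O)c(OCc3ccccc3)c(-c3ccc(OCc4ccccc4)c(OCc4ccccc4)c3)oc2c1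
F5 | step 8 | potassium 3-(benzyloxy)-2-[3,4-bis(benzyloxy)phenyl]-5-hydroxy-7-methoxy-4-oxo-4H-chromen-8-yl sulfate | COc1cc(O)c2c(=O)c(OCc3ccccc3)c(-c3ccc(OCc4ccccc4)c(OCc4ccccc4)c3)oc2c1OS(=O)(=O)[O-].[K+]
F6 | step 8 | 3-(benzyloxy)-2-[3,4-bis(benzyloxy)phenyl]-5,8-dihydroxy-7-methoxy-4H-chromen-4-one | COc1cc(O)c2c(=O)c(OCc3ccccc3)c(-c3ccc(OCc4ccccc4)c(OCc4ccccc4)c3)oc2c1O
F7 | step 8 | 3-(benzyloxy)-2-[3,4-bis(benzyloxy)phenyl]-5-hydroxy-7-methoxy-4-oxo-4H-chromen-8-yl acetate | COc1cc(O)c2c(=O)c(OCc3ccccc3)c(-c3ccc(OCc4ccccc4)c(OCc4ccccc4)c3)oc2c1OC(C)=O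
F8 | step 5 | 3-(benzyloxy)-2-[3,4-bis(benzyloxy)phenyl]-4H-pyran-4-one | O=c1ccoc(-c2ccc(OCc3ccccc3)c(OCc3ccccc3)c2)c1OCc1ccccc1
F9 | step 5 | 3-(benzyloxy)-2-[3,4-bis(benzyloxy)phenyl]-5-iodo-4H-pyran-4-one | O=c1c(I)coc(-c2ccc(OCc3ccccc3)c(OCc3ccccc3)c2)c1OCc1ccccc1
F10 | step 5 | {5-(benzyloxy)-6-[3,4-bis(benzyloxy)phenyl]-4-oxo-4H-pyran-3-yl}magnesium chloride | O=c1c([Mg]Cl)coc(-c2ccc(OCc3ccccc3)c(OCc3ccccc3)c2)c1OCc1ccccc1
F11 | step 5 | chloromagnesium pentacarbonyl{[5-(benzyloxy)-6-[3,4-bis(benzyloxy)phenyl]-4-oxo-4H-pyran-3-yl]carbonyl}chromate | Cl[Mg+].[O-]C(c1coc(-c2ccc(OCc3ccccc3)c(OCc3ccccc3)c2)c(OCc2ccccc2)c1=O)=[Cr](=C=O)(=C=O)(=C=O)(=C=O)=C=O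
F12 | step 6 | pentacarbonyl{methoxy[5-(benzyloxy)-6-[3,4-bis(benzyloxy)phenyl]-4-oxo-4H-pyran-3-yl]methylidene}chromium | COC(c1coc(-c2ccc(OCc3ccccc3)c(OCc3ccccc3)c2)c(OCc2ccccc2)c1=O)=[Cr](=C=O)(=C=O)(=C=O)(=C=O)=C=O
F13 | step 6 | tricarbonyl{η6-3-(benzyloxy)-2-[3,4-bis(benzyloxy)phenyl]-8-hydroxy-5,7-dimethoxy-4H-chromen-4-one}chromium, chromium bound to ring A | COc1cc(OC)c2c(=O)c(OCc3ccccc3)c(-c3ccc(OCc4ccccc4)c(OCc4ccccc4)c3)oc2c1O.O=C=[Cr](=C=O)=C=O
F14 | step 6 | 3-(benzyloxy)-2-[3,4-bis(benzyloxy)phenyl]-8-hydroxy-5,7-dimethoxy-4H-chromen-4-one | COc1cc(OC)c2c(=O)c(OCc3ccccc3)c(-c3ccc(OCc4ccccc4)c(OCc4ccccc4)c3)oc2c1O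
F15 | step 6 | 3-(benzyloxy)-2-[3,4-bis(benzyloxy)phenyl]-5,7-dimethoxy-4-oxo-4H-chromen-8-yl acetate | COc1cc(OC)c2c(=O)c(OCc3ccccc3)c(-c3ccc(OCc4ccccc4)c(OCc4ccccc4)c3)oc2c1OC(C)=O
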